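**Strategy.** The furan ring is cut at three bonds around C3: C3–C3a, C2–C3 and O1–C2. The feature used is that C3 is a carbonyl-level carbon (an enol ether) lying between C3a of ring A and the aryl-bearing C2, which is bonded to the phenolic O1. C3 can therefore be delivered as carbon monoxide, C2 as a carbene carbon and O1 as an ortho hydroxyl. One palladium-catalysed operation joins an ortho-iodophenol (ring A, carrying the C5 bromide and a pivalate-masked C6 oxygen), CO and the N-tosylhydrazone of pivalate-masked isovanillin (ring B) into the 2-arylbenzofuran-3(2H)-one. Enolate O-methylation, Stille prenylation and ester methanolysis finish the synthesis.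

Key step: step 6

Remark on the chemistry: the two phenols that take no part in the ring closure (C6–OH of ring A, C3'–OH of ring B) are carried as pivalates. A hindered aryl ester is chosen because the key step runs with aryloxide and carbonate at 80 °C, where less hindered aryl esters would be open to acyl transfer. The end game must stay basic, since the prenyl group beside the free C6 hydroxyl and the C3 enol ether are acid-sensitive.

Step 1
Reactants: 1 resorcinol
Product: 2 3-hydroxyphenyl pivalate
Conditions: PivCl (1 equiv), Et3N, THF, 0 °C to rt; resorcinol in excess (3 equiv)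
Reagents that add atoms: pivaloyl chloride, CC(C)(C)C(=O)Cl
Why: O-acylation of a phenol with an acid chloride, in which the large excess of the symmetrical diol biases the statistical outcome towards the monoester and unreacted resorcinol is washed out with water.

Step 2
Reactants: 2 3-hydroxyphenyl pivalate
Product: 3 2-bromo-5-hydroxyphenyl pivalate
Conditions: NBS (1.0 equiv), MeCN, −10 °C to rt
Reagents that add atoms: N-bromosuccinimide, O=C1CCC(=O)N1Br
Why: Electrophilic aromatic bromination, in which the free hydroxyl is by far the stronger director and NBS in MeCN brominates phenols para, so bromine should enter para to OH (ortho to the deactivated pivaloyloxy group), the minor ortho isomer being removed by chromatography.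

Step 3
Reactants: 3 2-bromo-5-hydroxyphenyl pivalate
Product: 4 2-bromo-5-hydroxy-4-iodophenyl pivalate
Conditions: NIS (1.05 equiv), TsOH (cat.), MeCN, rt
Reagents that add atoms: N-iodosuccinimide, O=C1CCC(=O)N1I
Why: Electrophilic aromatic iodination, in which the para position is blocked and the hydroxyl directs iodine to the ortho position that is also para to the pivaloyloxy group, the other ortho position between the two oxygens being shielded.

Step 4
Reactants: 5 3-hydroxy-4-methoxybenzaldehyde (isovanillin)
Product: 6 5-formyl-2-methoxyphenyl pivalate
Conditions: PivCl, Et3N, DMAP (cat.), CH2Cl2, 0 °C to rt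
Reagents that add atoms: pivaloyl chloride, CC(C)(C)C(=O)Cl
Why: DMAP-catalysed O-acylation of the single phenol, to which the aldehyde is inert.

Step 5
Reactants: 6 5-formyl-2-methoxyphenyl pivalate; 7 p-toluenesulfonyl hydrazide
Product: 8 2-methoxy-5-[(E)-(2-tosylhydrazinylidene)methyl]phenyl pivalate
Conditions: MeOH, rt
Reagents that add atoms: none
Why: Condensation of an aldehyde with a sulfonyl hydrazide to the hydrazone, which forms as the thermodynamically favoured E isomer and crystallises from methanol, while the aryl pivalate is untouched under these neutral conditions.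

Step 6
Reactants: 4 2-bromo-5-hydroxy-4-iodophenyl pivalate; 8 2-methoxy-5-[(E)-(2-tosylhydrazinylidene)methyl]phenyl pivalate; 9 carbon monoxide
Product: 11 5-bromo-2-(4-methoxy-3-pivaloyloxyphenyl)-3-oxo-2,3-dihydro-1-benzofuran-6-yl pivalate (racemic), via aryldiazomethane 10 (not isolated)
Conditions: Pd(PPh3)4 (5 mol %), K2CO3 (3 equiv), CO (3 bar), 1,4-dioxane, 80 °C, 8 added slowly; then aq NH4Cl
Reagents that add atoms: none
Why: Proposed new method: zerovalent palladium should insert into the C–I bond of the phenoxide of 4 in preference to the C–Br bond, CO insertion gives an aroylpalladium species (C3–C3a), diazoalkane 10 released from 8 by K2CO3 forms a palladium carbene, and migration of the aroyl group to the carbene carbon forges C2–C3 and leaves a palladium C-enolate that is also a π-benzyl complex and has no β-hydrogen. The ortho aryloxide then forms O1–C2, either by C–O reductive elimination from a six-membered oxapalladacycle or by attack on the π-benzyl carbon, which is a 5-exo-tet closure of the furanone ring and returns zerovalent palladium. The closest known reaction types are the carbonylative coupling of aryl iodides with N-tosylhydrazones through acyl migratory insertion and palladium carbene three-component couplings in which a π-allyl or π-benzyl intermediate is captured by a nucleophile; the capture of the acyl-insertion enolate by oxygen is the untried part. C2 is a new stereocenter but is formed racemic, since nothing chiral is present, and this is of no consequence because C2 becomes sp2 in step 7. The step needs CO insertion before carbene insertion and ring closure before protonation or intermolecular aryloxycarbonylation; CO pressure, slow addition of 8 that keeps 10 dilute, and the intramolecular position of the ortho oxygen are meant to secure this. The pivalates resist acyl transfer to aryloxide, and the C5 bromide is slow to add to Pd(PPh3)4 at this temperature.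

Step 7
Reactants: 11 5-bromo-2-(4-methoxy-3-pivaloyloxyphenyl)-3-oxo-2,3-dihydro-1-benzofuran-6-yl pivalate
Product: 12 5-bromo-3-methoxy-2-(4-methoxy-3-pivaloyloxyphenyl)-1-benzofuran-6-yl pivalate
Conditions: Me2SO4, K2CO3, acetone, 50 °C, Ar
Reagents that add atoms: dimethyl sulfate, COS(=O)(=O)OC
Why: O-alkylation of an enolate (Williamson-type), in which the hard electrophile, the potassium counter-ion in a polar solvent and the gain of benzofuran aromaticity favour attack of the ambident 2-aryl-3-oxo enolate through oxygen, which also removes the C2 stereocenter, while exclusion of air prevents autoxidation at C2.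

Step 8
Reactants: 12 5-bromo-3-methoxy-2-(4-methoxy-3-pivaloyloxyphenyl)-1-benzofuran-6-yl pivalate; 13 tributyl(3-methylbut-2-enyl)stannane
Product: 14 3-methoxy-2-(4-methoxy-3-pivaloyloxyphenyl)-5-(3-methylbut-2-enyl)-1-benzofuran-6-yl pivalate
Conditions: Pd(PPh3)4 (10 mol %), DMF, 100 °C
Reagents that add atoms: none
Why: Stille cross-coupling, in which zerovalent palladium adds to the only C–Br bond, the allylic stannane transmetalates and reductive elimination at the unsubstituted allyl terminus gives the linear 3-methylbut-2-enyl group under neutral conditions that leave the pivalates and the enol ether intact.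

Step 9
Reactants: 14 3-methoxy-2-(4-methoxy-3-pivaloyloxyphenyl)-5-(3-methylbut-2-enyl)-1-benzofuran-6-yl pivalate
Product: 15 2-(3-hydroxy-4-methoxyphenyl)-3-methoxy-5-(3-methylbut-2-enyl)-1-benzofuran-6-ol (target)
Conditions: K2CO3 (3 equiv), MeOH–THF, 40 °C, Ar; then aq NH4Cl
Reagents that add atoms: none
Why: Base-mediated transesterification (methanolysis) of the two aryl pivalates, which are activated esters with aryloxide leaving groups, in a basic medium that avoids acid-promoted cyclisation of the ortho-prenylphenol to a chroman and hydrolysis of the C3 enol ether; the target has no stereocenter.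

**Compound list**

1 | resorcinol | Oc1cccc(O)c1 | starting material
2 | 3-hydroxyphenyl pivalate | CC(C)(C)C(=O)Oc1cccc(O)c1 | intermediate
3 | 2-bromo-5-hydroxyphenyl pivalate | CC(C)(C)C(=O)Oc1cc(O)ccc1Br | intermediate
4 | 2-bromo-5-hydroxy-4-iodophenyl pivalate | CC(C)(C)C(=O)Oc1cc(O)c(I)cc1Br | intermediate
5 | 3-hydroxy-4-methoxybenzaldehyde (isovanillin) | COc1ccc(C=O)cc1O | starting material
6 | 5-formyl-2-methoxyphenyl pivalate | COc1ccc(C=O)cc1OC(=O)C(C)(C)C | intermediate
7 | p-toluenesulfonyl hydrazide | Cc1ccc(cc1)S(=O)(=O)NN | starting material
8 | 2-methoxy-5-[(E)-(2-tosylhydrazinylidene)methyl]phenyl pivalate | COc1ccc(/C=N/NS(=O)(=O)c2ccc(C)cc2)cc1OC(=O)C(C)(C)C | intermediate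
9 | carbon monoxide | [C-]#[O+] | starting material
10 | 5-(diazomethyl)-2-methoxyphenyl pivalate (aryldiazomethane, not isolated) | COc1ccc(C=[N+]=[N-])cc1OC(=O)C(C)(C)C | intermediate
11 | 5-bromo-2-(4-methoxy-3-pivaloyloxyphenyl)-3-oxo-2,3-dihydro-1-benzofuran-6-yl pivalate (racemic) | O=C1c2cc(Br)c(OC(=O)C(C)(C)C)cc2OC1c1ccc(OC)c(OC(=O)C(C)(C)C)c1 | intermediate
12 | 5-bromo-3-methoxy-2-(4-methoxy-3-pivaloyloxyphenyl)-1-benzofuran-6-yl pivalate | COc1c(-c2ccc(OC)c(OC(=O)C(C)(C)C)c2)oc2cc(OC(=O)C(C)(C)C)c(Br)cc12 | intermediate
13 | tributyl(3-methylbut-2-enyl)stannane | CC(C)=CC[Sn](CCCC)(CCCC)CCCC | starting material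
14 | 3-methoxy-2-(4-methoxy-3-pivaloyloxyphenyl)-5-(3-methylbut-2-enyl)-1-benzofuran-6-yl pivalate | COc1c(-c2ccc(OC)c(OC(=O)C(C)(C)C)c2)oc2cc(OC(=O)C(C)(C)C)c(CC=C(C)C)cc12 | intermediate
15 | 2-(3-hydroxy-4-methoxyphenyl)-3-methoxy-5-(3-methylbut-2-enyl)-1-benzofuran-6-ol | COc1ccc(-c2oc3cc(O)c(CC=C(C)C)cc3c2OC)cc1O | target

**Step count.** Total steps: 9. Longest linear sequence: 7 steps (steps 1, 2, 3, 6, 7, 8, 9).

**Steps most likely to fail**

1. Step 6 (Proposed new method).
   - What may go wrong: protonation of the palladium enolate before the C–O bond forms (open-chain ketone), intermolecular aryloxycarbonylation of the aroylpalladium species by aryloxide or by the enolate of the product, carbene dimerisation, or carbene insertion ahead of CO insertion.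
   - Fallback (known chemistry): it sets out from 3, with 8 as partner, and comes back to the route at 11.
   - Bromophenol 3 is formylated ortho to the hydroxyl, at the position para to the pivaloyloxy group, with MgCl2, Et3N and paraformaldehyde in MeCN at reflux (magnesium-mediated ortho-formylation of phenols). This gives the salicylaldehyde 2-bromo-4-formyl-5-hydroxyphenyl pivalate F1.
   - Heating F1 with hydrazone 8 and K2CO3 in 1,4-dioxane should give the deoxybenzoin 2-bromo-5-hydroxy-4-[(4-methoxy-3-pivaloyloxyphenyl)acetyl]phenyl pivalate F2. This is the homologation of an aromatic aldehyde to a benzyl ketone by the diazoalkane released from a tosylhydrazone, with 1,2-hydride shift.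
   - Bromination alpha to the ketone with CuBr2 in EtOAc–CHCl3 at reflux gives the bromoketone 2-bromo-4-[bromo(4-methoxy-3-pivaloyloxyphenyl)acetyl]-5-hydroxyphenyl pivalate F3 (racemic).
   - K2CO3 in acetone at rt closes O1–C2 by intramolecular displacement of bromide, which returns the route at 11.
   - Open-chain ketone formed in a partly failed step 6 is the same compound F2 and can join this sequence there.

2. Step 8.
   - What may go wrong: transposition of the allyl unit during transmetalation or reductive elimination (branched 1,1-dimethylallyl isomer), migration of the double bond into conjugation, or slow oxidative addition at the hindered bromide followed by protodebromination.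
   - Fallback: it sets out from 12 and comes back to the route at 14.
   - Stille coupling of 12 with allyltributylstannane (Pd(PPh3)4, DMF, 100 °C) uses a smaller allyl donor for which transposition leads to the same product. It gives the allyl compound 3-methoxy-2-(4-methoxy-3-pivaloyloxyphenyl)-5-(prop-2-enyl)-1-benzofuran-6-yl pivalate F4.
   - Olefin cross-metathesis of F4 with excess 2-methylbut-2-ene (second-generation Grubbs catalyst, CH2Cl2, 40 °C) turns the allyl into the prenyl group and gives 14.

3. Step 7.
   - What may go wrong: alkylation of the ambident enolate at C2 instead of at oxygen, or autoxidation of the enolate at C2.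
   - Fallback: it sets out from 11 and comes back to the route at 12.
   - Ketone 11 is heated with trimethyl orthoformate and catalytic TsOH in MeOH at 50 °C. The ketone is converted into the ketal 5-bromo-3,3-dimethoxy-2-(4-methoxy-3-pivaloyloxyphenyl)-2,3-dihydro-1-benzofuran-6-yl pivalate F5 (racemic).
   - Under the same conditions F5 loses methanol to give the aromatic enol ether 12 (acid-catalysed ketalisation and elimination). This route puts the methyl group on oxygen by construction and never forms the enolate.

**Further compounds**

F1 | step 6 | 2-bromo-4-formyl-5-hydroxyphenyl pivalate | CC(C)(C)C(=O)Oc1cc(O)c(C=O)cc1Br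
F2 | step 6 | 2-bromo-5-hydroxy-4-[(4-methoxy-3-pivaloyloxyphenyl)acetyl]phenyl pivalate | CC(C)(C)C(=O)Oc1cc(O)c(cc1Br)C(=O)Cc1ccc(OC)c(OC(=O)C(C)(C)C)c1
F3 | step 6 | 2-bromo-4-[bromo(4-methoxy-3-pivaloyloxyphenyl)acetyl]-5-hydroxyphenyl pivalate (racemic) | CC(C)(C)C(=O)Oc1cc(O)c(cc1Br)C(=O)C(Br)c1ccc(OC)c(OC(=O)C(C)(C)C)c1
F4 | step 8 | 3-methoxy-2-(4-methoxy-3-pivaloyloxyphenyl)-5-(prop-2-enyl)-1-benzofuran-6-yl pivalate | COc1c(-c2ccc(OC)c(OC(=O)C(C)(C)C)c2)oc2cc(OC(=O)C(C)(C)C)c(CC=C)cc12
F5 | step 7 | 5-bromo-3,3-dimethoxy-2-(4-methoxy-3-pivaloyloxyphenyl)-2,3-dihydro-1-benzofuran-6-yl pivalate (racemic) | COC1(OC)c2cc(Br)c(OC(=O)C(C)(C)C)cc2OC1c1ccc(OC)c(OC(=O)C(C)(C)C)c1
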